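**The pitfall.** Dividing the G charged by the J charged promised 20.0 units per chain, but that counts every Z as a chain, while Z met E at 0.640 /s and G at 0.0840 /s, faster at the start.

G 1.0 mM; J 5 mol%; E 40 µM; time 1.0 min

    G + Z → D + X (k1 = 84 /M/s)
    G + D → X + D, rate k2*[D]*[G] (k2 = 780 /M/s)
    Z + E → Z.E (k3 = 16000 /M/s)
    J → Z (k4 = 0.093 /s)

- the average divides the monomer in chains by the number of chains begun, living and dead together
- run time (flask): 1.0 min

1. whether the average number of monomer units in a chain (chains begun, living or dead) reaches 8.0 by 1.0 min (yes / no)
2. average number of monomer units in a chain (chains begun, living or dead) at 1.0 min

**The surplus.** The J charged less the E charged came to 0.0100 mM, and I called this the surplus. Each E takes one Z, so once J had released its charge, the chains had to number at least this. J halved every 7.45 s, and the run held 8.05 such half-lives.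

**The curve.** The length started at one unit, since each chain begins with one X. While chains rose in proportion to time, the X added rose as its square, so I took the slope as half the growth constant times the G charged, 0.390 /s. That put the crossing of 8.0 near 0.299 min, or 2.41 half-lives of J. Past the knee, taking the chains as steady, I expected a slope twice as steep, 0.780 /s, easing as G fell, and with the surplus as the chain count a level of 100. With the surplus as the chain count, G had a lifetime of 2.14 min, which is a pseudo-first-order decay. Counting those chains from the first second gave 0.374 mM of X and a length of 37.4, so I answered yes.

**The forecast.** The forecast said yes and 27, with a range of 23 to 32, starting from “Each Z that reaches G starts a chain”. Its length was lower than mine.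

**The result.** The flask gave yes and a length of 27.2, lower than my reckoning. The length crossed 8.0 at 0.309 min. At 1.00 min the flask held 0.0124 mM of D, 1.24 times the surplus. At 10.0 min it held 0.0128 mM of D with X at 99.7%, a length of 78.2, below the 100 that the surplus gives.

(The constants used here were chosen freely, and the outcome is calculated.)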